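**Strategy.** The dihydrofuran ring is disconnected at the bond between the benzylic carbinol carbon C3 and arene carbon C3a, ortho to the ring oxygen O1. Because C3 carries oxygen and sits next to the stereocentre C2, it can be an aldehyde carbon attacked by an aryl–chromium centre at C3a: an intramolecular Nozaki–Hiyama–Kishi reaction closes the five-membered ring and sets the C3 carbinol trans to the C2 substituent in one operation. The precursor is an open-chain (R)-α-aryloxy aldehyde bearing an ortho iodide, made by a palladium-catalysed stereoconvergent opening of racemic isopropenyloxirane with an iodophenol. Two esterifications, a ketone transfer hydrogenation and a final allylic oxidation complete the target.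

Key step: step 4

Remark: benzofuran numbering (O1, C2, C3, C3a, C4 to C7, C7a) is used throughout; the sense of induction of the ligand in step 2 is assigned by analogy with related vinyl epoxide openings, and the mirror-image ligand is taken if a first run shows the opposite sense.

**Step 1**
Reactants: 1 methacrolein (2-methylprop-2-enal)
Product: 3 2-(prop-1-en-2-yl)oxirane (racemic), via sulfonium betaine 2 (not isolated)
Conditions: Me3S+ I−, n-BuLi, THF, −10 °C; then 1, −10 °C to rt; fractional distillation
Reagents that add atoms: trimethylsulfonium iodide, C[S+](C)C.[I-]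
Why: Corey–Chaykovsky epoxidation, in which the unstabilised sulfonium ylide adds 1,2 to the enal carbonyl and betaine 2 closes with loss of dimethyl sulfide; the epoxide is racemic, which step 2 tolerates.

**Step 2**
Reactants: 3 2-(prop-1-en-2-yl)oxirane (racemic); 4 1-(4-hydroxy-3-iodophenyl)ethanone
Product: 6 (2R)-2-(4-acetyl-2-iodophenoxy)-3-methylbut-3-en-1-ol, via π-allylpalladium alkoxide 5 (not isolated)
Conditions: Pd2(dba)3·CHCl3 (1 mol%), (S,S)-DACH-naphthyl Trost ligand (3 mol%), CH2Cl2, rt
Reagents that add atoms: none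
Why: Palladium-catalysed dynamic kinetic asymmetric allylic etherification (Tsuji–Trost type), in which both epoxide enantiomers ionise to π-allyl complex 5, whose faces interconvert faster than the phenol attacks, so the chiral ligand sets C2 as R from racemic 3; hydrogen bonding to the alkoxide directs attack to the adjacent allyl terminus, and ortho-iodophenols are known to survive such catalysts at room temperature.

**Step 3**
Reactants: 6 (2R)-2-(4-acetyl-2-iodophenoxy)-3-methylbut-3-en-1-ol
Product: 7 (2R)-2-(4-acetyl-2-iodophenoxy)-3-methylbut-3-enal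
Conditions: Dess–Martin periodinane, NaHCO3, CH2Cl2, 0 °C to rt; used at once
Reagents that add atoms: none
Why: Buffered Dess–Martin oxidation converts the primary alcohol to the aldehyde without base, so the α-aryloxy, β,γ-unsaturated centre should neither epimerise nor move into conjugation; the ketone and the aryl iodide are inert.

**Step 4**
Reactants: 7 (2R)-2-(4-acetyl-2-iodophenoxy)-3-methylbut-3-enal
Product: 10 1-[(2R,3S)-3-hydroxy-2-(prop-1-en-2-yl)-2,3-dihydro-1-benzofuran-5-yl]ethanone, via arylchromium dichloride 8 (not isolated), via chromium alkoxide 9 (not isolated)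
Conditions: CrCl2 (6 equiv), NiCl2 (5 mol%), DMF, rt; aqueous work-up
Reagents that add atoms: none
Why: Divalent chromium reduces NiCl2 to zerovalent nickel, which inserts into the C–I bond; transmetalation gives arylchromium 8 (trivalent chromium), whose aryl carbon C3a adds to the tethered aldehyde carbon C3 to give alkoxide 9, hydrolysed on work-up. This is an intramolecular Nozaki–Hiyama–Kishi reaction of an aryl iodide with an aldehyde. The dihydrofuran ring closes in the 5-exo-trig mode, the carbonyl oxygen staying outside the ring. The new C3 stereocentre is controlled by the existing C2 centre: ring closure holds the carbonyl oxygen and the aldehyde hydrogen on opposite faces of the forming ring, and the oxygen with its chromium and ligands takes the face away from the isopropenyl group, which should give the 2,3-trans alcohol (3S). The step needs selectivity for the aldehyde over the aryl methyl ketone and the isopropenyl alkene, which the aldehyde preference of organochromium reagents and the fast nickel-to-chromium transmetalation secure. It also needs the α-aryloxy aldehyde to keep its configuration, which the non-basic medium and the fast intramolecular addition should allow.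

**Step 5**
Reactants: 10 1-[(2R,3S)-3-hydroxy-2-(prop-1-en-2-yl)-2,3-dihydro-1-benzofuran-5-yl]ethanone; 11 3-methylbutanoyl chloride
Product: 12 (2R,3S)-5-acetyl-2-(prop-1-en-2-yl)-2,3-dihydro-1-benzofuran-3-yl 3-methylbutanoate
Conditions: pyridine, DMAP (cat.), CH2Cl2, 0 °C
Reagents that add atoms: none
Why: Acylation of the secondary benzylic alcohol with an acid chloride under nucleophilic catalysis takes place at oxygen, so no stereocentre is touched.

**Step 6**
Reactants: 12 (2R,3S)-5-acetyl-2-(prop-1-en-2-yl)-2,3-dihydro-1-benzofuran-3-yl 3-methylbutanoate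
Product: 13 (2R,3S)-5-[(1R)-1-hydroxyethyl]-2-(prop-1-en-2-yl)-2,3-dihydro-1-benzofuran-3-yl 3-methylbutanoate
Conditions: RuCl[(R,R)-TsDPEN](p-cymene) (1 mol%), HCO2H/Et3N (5:2), CH2Cl2, rt
Reagents that add atoms: none
Why: Noyori asymmetric transfer hydrogenation of an aryl methyl ketone, in which the R,R catalyst should deliver hydride to the face that gives the (R)-carbinol; the ester and the 1,1-disubstituted alkene are inert to the ruthenium hydride.

**Step 7**
Reactants: 13 (2R,3S)-5-[(1R)-1-hydroxyethyl]-2-(prop-1-en-2-yl)-2,3-dihydro-1-benzofuran-3-yl 3-methylbutanoate; 14 (2R)-2-methylbutanoic acid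
Product: 16 (2R,3S)-5-[(1R)-1-{[(2R)-2-methylbutanoyl]oxy}ethyl]-2-(prop-1-en-2-yl)-2,3-dihydro-1-benzofuran-3-yl 3-methylbutanoate, via O-acylisourea 15 (not isolated)
Conditions: DIC, DMAP (cat.), CH2Cl2, 0 °C to rt
Reagents that add atoms: none
Why: Steglich esterification through O-acylisourea 15 with DMAP as acyl-transfer catalyst acylates the carbinol oxygen with retention, and the α-centre of the acid should not enolise under these mild conditions.

**Step 8**
Reactants: 16 (2R,3S)-5-[(1R)-1-{[(2R)-2-methylbutanoyl]oxy}ethyl]-2-(prop-1-en-2-yl)-2,3-dihydro-1-benzofuran-3-yl 3-methylbutanoate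
Product: 19 (2R,3S)-5-[(1R)-1-{[(2R)-2-methylbutanoyl]oxy}ethyl]-2-(3-oxoprop-1-en-2-yl)-2,3-dihydro-1-benzofuran-3-yl 3-methylbutanoate, via allylseleninic acid 17 (not isolated), via allylic alcohol 18 (not isolated)
Conditions: SeO2, 1,4-dioxane, 80 °C
Reagents that add atoms: selenium dioxide, O=[Se]=O
Why: Riley allylic oxidation, in which the ene reaction of SeO2 at the terminal alkene carbon takes a methyl hydrogen (the C2 hydrogen lies near the alkene plane and is poorly aligned), seleninic acid 17 undergoes a 2,3-sigmatropic shift to allylic alcohol 18, and further oxidation gives the enal; no stereocentre is involved.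

**Compound list**
1 | methacrolein (2-methylprop-2-enal) | C=C(C)C=O | starting material
2 | sulfonium betaine from ylide addition to 1 (racemic) | C=C(C)C([O-])C[S+](C)C | intermediate (not isolated)
3 | 2-(prop-1-en-2-yl)oxirane (racemic) | C=C(C)C1CO1 | intermediate
4 | 1-(4-hydroxy-3-iodophenyl)ethanone | CC(=O)c1ccc(O)c(I)c1 | starting material
5 | π-allylpalladium alkoxide (divalent palladium, drawn as the σ-allyl form, ligand omitted) | [O-]CC=C(C)C[Pd+] | intermediate (not isolated)
6 | (2R)-2-(4-acetyl-2-iodophenoxy)-3-methylbut-3-en-1-ol | C=C(C)[C@H](CO)Oc1ccc(C(C)=O)cc1I | intermediate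
7 | (2R)-2-(4-acetyl-2-iodophenoxy)-3-methylbut-3-enal | C=C(C)[C@H](C=O)Oc1ccc(C(C)=O)cc1I | intermediate
8 | arylchromium dichloride from 7 (trivalent chromium) | C=C(C)[C@H](C=O)Oc1ccc(C(C)=O)cc1[Cr](Cl)Cl | intermediate (not isolated)
9 | chromium alkoxide of 10 (trivalent chromium) | C=C(C)[C@H]1Oc2ccc(C(C)=O)cc2[C@@H]1O[Cr](Cl)Cl | intermediate (not isolated)
10 | 1-[(2R,3S)-3-hydroxy-2-(prop-1-en-2-yl)-2,3-dihydro-1-benzofuran-5-yl]ethanone | C=C(C)[C@H]1Oc2ccc(C(C)=O)cc2[C@@H]1O | intermediate
11 | 3-methylbutanoyl chloride | CC(C)CC(=O)Cl | starting material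
12 | (2R,3S)-5-acetyl-2-(prop-1-en-2-yl)-2,3-dihydro-1-benzofuran-3-yl 3-methylbutanoate | C=C(C)[C@H]1Oc2ccc(C(C)=O)cc2[C@@H]1OC(=O)CC(C)C | intermediate
13 | (2R,3S)-5-[(1R)-1-hydroxyethyl]-2-(prop-1-en-2-yl)-2,3-dihydro-1-benzofuran-3-yl 3-methylbutanoate | C=C(C)[C@H]1Oc2ccc([C@@H](C)O)cc2[C@@H]1OC(=O)CC(C)C | intermediate
14 | (2R)-2-methylbutanoic acid | CC[C@@H](C)C(=O)O | starting material
15 | O-acylisourea from 14 and DIC | CC[C@@H](C)C(=O)OC(=NC(C)C)NC(C)C | intermediate (not isolated)
16 | (2R,3S)-5-[(1R)-1-{[(2R)-2-methylbutanoyl]oxy}ethyl]-2-(prop-1-en-2-yl)-2,3-dihydro-1-benzofuran-3-yl 3-methylbutanoate | C=C(C)[C@H]1Oc2ccc([C@@H](C)OC(=O)[C@H](C)CC)cc2[C@@H]1OC(=O)CC(C)C | intermediate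
17 | allylseleninic acid from the ene reaction of 16 | C=C(C[Se](=O)O)[C@H]1Oc2ccc([C@@H](C)OC(=O)[C@H](C)CC)cc2[C@@H]1OC(=O)CC(C)C | intermediate (not isolated)
18 | (2R,3S)-2-(3-hydroxyprop-1-en-2-yl)-5-[(1R)-1-{[(2R)-2-methylbutanoyl]oxy}ethyl]-2,3-dihydro-1-benzofuran-3-yl 3-methylbutanoate | C=C(CO)[C@H]1Oc2ccc([C@@H](C)OC(=O)[C@H](C)CC)cc2[C@@H]1OC(=O)CC(C)C | intermediate (not isolated)
19 | (2R,3S)-5-[(1R)-1-{[(2R)-2-methylbutanoyl]oxy}ethyl]-2-(3-oxoprop-1-en-2-yl)-2,3-dihydro-1-benzofuran-3-yl 3-methylbutanoate | C=C(C=O)[C@H]1Oc2ccc([C@@H](C)OC(=O)[C@H](C)CC)cc2[C@@H]1OC(=O)CC(C)C | target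

**Total step count:** 8
**Longest linear sequence:** 8 steps (1 to 19)

**Steps most likely to fail**

Step 4. The aryl addition may show poor facial selectivity and favour the 2,3-cis alcohol, and the aldehyde may enolise before the ring closes. The fallback sets out from 7 and comes back at 12. The cyclisation is run as in step 4, and the cis alcohol 1-[(2R,3R)-3-hydroxy-2-(prop-1-en-2-yl)-2,3-dihydro-1-benzofuran-5-yl]ethanone F1 is esterified under Mitsunobu conditions (3-methylbutanoic acid, PPh3, DIAD, toluene, 0 °C). This inverts C3 and should give isovalerate 12 directly. Any trans alcohol 10 from the same run is acylated as in step 5, so both diastereomers converge on 12 and the C3 configuration is then fixed by the substitution, not by the addition.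

Step 8. The ene reaction may abstract the C2 hydrogen instead of a methyl hydrogen, or hot selenous acid may solvolyse the benzylic esters. The fallback sets out from 16 and comes back at 19. Ene-type allylic chlorination with hypochlorous acid (NaOCl, CeCl3·7H2O, CH2Cl2/H2O, 0 °C) should give the allylic chloride (2R,3S)-2-(3-chloroprop-1-en-2-yl)-5-[(1R)-1-{[(2R)-2-methylbutanoyl]oxy}ethyl]-2,3-dihydro-1-benzofuran-3-yl 3-methylbutanoate F2. An N-oxide variant of the Kornblum oxidation (4-methylmorpholine N-oxide, NaI cat., MeCN, rt) then converts the chloromethyl group to the aldehyde of 19 at room temperature.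

Step 2. The phenol may attack the distal allyl terminus and give the linear ether, enantioselection may be low with this acidic phenol, or zerovalent palladium may insert into the C–I bond. The fallback sets out from 3 and comes back at 6. Hydrolytic kinetic resolution of racemic 3 gives (2S)-3-methylbut-3-ene-1,2-diol F3; the conditions are (salen)Co(OAc) (trivalent cobalt; the enantiomer of the catalyst that leads to the S diol) with 0.45 equiv H2O at 0 °C to rt. Selective silylation of the primary hydroxyl (TBSCl, imidazole, CH2Cl2, 0 °C) gives (2S)-1-[(tert-butyldimethylsilyl)oxy]-3-methylbut-3-en-2-ol F4. Mitsunobu etherification with phenol 4 (PPh3, DIAD, toluene, 0 °C) inverts the carbinol and gives 1-[4-({(2R)-1-[(tert-butyldimethylsilyl)oxy]-3-methylbut-3-en-2-yl}oxy)-3-iodophenyl]ethanone F5. Methanolysis of the silyl ether (HCl cat., MeOH, 0 °C) returns 6.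

**Further compounds**
F1 | step 4 | 1-[(2R,3R)-3-hydroxy-2-(prop-1-en-2-yl)-2,3-dihydro-1-benzofuran-5-yl]ethanone | C=C(C)[C@H]1Oc2ccc(C(C)=O)cc2[C@H]1O
F2 | step 8 | (2R,3S)-2-(3-chloroprop-1-en-2-yl)-5-[(1R)-1-{[(2R)-2-methylbutanoyl]oxy}ethyl]-2,3-dihydro-1-benzofuran-3-yl 3-methylbutanoate | C=C(CCl)[C@H]1Oc2ccc([C@@H](C)OC(=O)[C@H](C)CC)cc2[C@@H]1OC(=O)CC(C)C
F3 | step 2 | (2S)-3-methylbut-3-ene-1,2-diol | C=C(C)[C@@H](CO)O
F4 | step 2 | (2S)-1-[(tert-butyldimethylsilyl)oxy]-3-methylbut-3-en-2-ol | C=C(C)[C@@H](CO[Si](C)(C)C(C)(C)C)O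
F5 | step 2 | 1-[4-({(2R)-1-[(tert-butyldimethylsilyl)oxy]-3-methylbut-3-en-2-yl}oxy)-3-iodophenyl]ethanone | C=C(C)[C@H](CO[Si](C)(C)C(C)(C)C)Oc1ccc(C(C)=O)cc1I
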